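Take the constants first: one for the making of target, one for its loss, both read from the earlier runs.

| flask | substrate | coupling partner | time |
|---|---|---|---|
| ochre | 0.600 M | 0.600 M |  |
| grey | 0.360 M | 0.360 M |  |
| teal | 1.80 M | 0.600 M |  |
| violet | 0.600 M | 1.80 M |  |
| blue | 0.600 M | 0.600 M | 21 h |

- ochre run (time / h: [target] / M): 0.65: 0.1072; 1.3: 0.1760; 1.9: 0.2123; 2.6: 0.2493; 3.2: 0.2705; 3.9: 0.2893; 4.5: 0.2957; 5.2: 0.3095
- grey run (time / h: [target] / M): 0.65: 0.0433; 1.3: 0.0673; 1.9: 0.0882; 2.6: 0.1119; 3.2: 0.1220; 3.9: 0.1356; 4.5: 0.1420; 5.2: 0.1486
- teal run (time / h: [target] / M): 0.65: 0.2588; 1.3: 0.3683; 1.9: 0.4205; 2.6: 0.4463; 3.2: 0.4609; 3.9: 0.4651; 4.5: 0.4691; 5.2: 0.4641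
- violet run (time / h: [target] / M): 0.65: 0.3165; 1.3: 0.4322; 1.9: 0.4747; 2.6: 0.4982; 3.2: 0.4989; 3.9: 0.4955; 4.5: 0.4839; 5.2: 0.4714

(standard deviation of a reading: 0.002 M)

- Overall: substrate + coupling partner -> target.
- Constant volume, constant temperature.
- "The second partner" is coupling partner.
- An order is taken over about fifteen percent of the charge, up and down.

* the exponent of [coupling partner] in the starting rate at the charge of the ochre run (at the point where two percent of the substrate have become target)
* the exponent of [substrate] in the starting rate at the charge of the ochre run (at the point where two percent of the substrate have become target) (one fixed amount of target, the same in the runs compared)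
* target in the blue run at 21 h, as a share of the substrate charged

For the making constant k, in rate = k[substrate][coupling partner], use the first ochre reading. The charges are equal, so neither reactant is the limiting reagent, and the reciprocal of the substrate left climbs in a straight line with time:

k = 0.558 M⁻¹ h⁻¹

Continue that line to 21 h for the blue run, whose charge is the ochre charge, and call M the target ever made:

M = 0.525 M

Now read the loss from the tail of the violet run, where substrate and coupling partner both fall while their difference stays at 1.20 M. Put the first violet reading into the integrated law for unequal charges to get the violet making constant, 0.713 M⁻¹ h⁻¹. That law leaves 0.0144 M of substrate in the violet run at 3.9 h and 0.00469 M at 5.2 h, so about 0.00969 M of target is still made between those times. Add this to the fall in the readings and divide by the time and the mean level to get the loss constant, the fraction of the target present that goes each hour: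

L = 0.0538 h⁻¹

Solve two extreme flasks. If nothing is lost, the blue run holds 87.5 % of its substrate charge. If all of M is made at the start and then decays for the whole 21 h, it holds 28.3 %.

The target of the real blue flask is made over time, so the flask lies between them. Replace the spread of ages by their mean, the area under the making curve divided by M:

mean age = 16.9 h

This mean age is shorter than 21 h; put it into the decay:

share at 21 h = 35.3 %

The forecast gave orders of 1.15 in coupling partner and 0.9 in substrate and, saying “the plateau of about 0.32 M erodes to about 0.29 M by 21 h”, a blue share of 49 % (44 % to 55 %), more than my reckoning.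

The flask gives orders of 1.2 in coupling partner and 1.0 in substrate, and a blue share of 37.1 %, more than my 35.3 %. The fit in which the product binds the substrate puts the blue run at 62.5 %.

    substrate + coupling partner → target (0.5004 M⁻¹ h⁻¹)
    substrate + 2 coupling partner → target + coupling partner (0.1530 M⁻² h⁻¹)
    2 substrate → homo dimer (0.05472 M⁻¹ h⁻¹)
    target → decomposed product (0.04644 h⁻¹)

Put L to the grey run: let its reading of 0.1119 M at 2.6 h stand for its mean level up to 5.2 h, so that it has lost 0.0313 M by then. With its reading of 0.1486 M at that time, the grey run has made 0.180 M, which is 50.0 % of its substrate charge.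

The runs are simulated for an exercise; noise was put on by code.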